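The constant we have to work with is a single one, the rate of the main step, and it must be read from the earlier run before any of these flasks can be reckoned.

common to all: E 1.7 mM
- west: Q 2.5 M; temperature 10 °C; run made earlier
- red: Q 1.7 M; temperature 10 °C; time 15 min
- teal: Q 1.7 M; temperature −5 °C; time 15 min
- green: Q 1.7 M; temperature 25 °C; time 15 min
- grey: Q 1.7 M; at −5 °C until 8.0 min, from then on at 25 °C; time 15 min

west run (percent of the Q charged): time / s: L / % = 10.0: 0.3; 15.0: 1.8; 25.0: 2.4; 40.0: 3.4; 50.0: 4.9; 80.0: 7.5; 90.0: 7.9

(readings scatter by 0.3 percentage points)

1. the best flask by amount of L, in percent of the Q charged; "all alike" if 1.5 percentage points covers them all (red / teal / green / grey / all alike)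
2. amount of L at the end, in percent of the Q charged, red
3. amount of L at the end, in percent of the Q charged, teal
4. amount of L at the end, in percent of the Q charged, green
5. amount of L at the end, in percent of the Q charged, grey

- in a conversion Z counts as not yet reacted
- a reading or a percentage of L counts all its forms, free or not
- the earlier runs do not show what temperature does; that part of a forecast is a guess

We begin with the main step alone, Q turning to L on E, and take it as first order in Q, which a west run at one charge of Q cannot test. The last west reading, 7.9% at 90.0 s, then gives a pseudo-first-order constant k′ = 0.0549 min⁻¹ at 1.7 mM of E, a reading that carries the scatter. Red has the E and the temperature of the west run, so k′ times its time gives 0.823. This number is the reach N, for the main step alone the natural logarithm of Q charged over Q left. A fraction e^(−N) of the Q stays and the rest is L, so red comes to 56.1%.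

Next we add temperature. The runs do not show what it does, so we guess that rates double for every 10 °C, which means a factor of 2.83 from 10 °C up to 25 °C and the same factor down to −5 °C. Teal's reach is then 0.291, or 25.2%, and green's is 2.33, or 90.2%. Grey adds its cold and hot stretches to 1.24, or 71.1%.

The rest we cannot size. Z and any loss of E do not show in a west run of 90.0 s, which keeps to a straight line. We expect both to lower L, so we take these figures as high, with green on top.

The forecast names green as best, with 68% for red, 27% for teal, 94% for green and 80% for grey, each above our figure, and it notes: "Catalyst death when hot is untested". The flasks give 29.1% for red, 14.4% for teal, 38.4% for green and 30.9% for grey, each below our figure, and green is best.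

    Q ⇌ Z (K = 0.930, k = 0.110 min⁻¹, Ea = 80.0 kJ mol⁻¹, ΔH = 38.0 kJ mol⁻¹)
    Q + E → E + L (k = 140 M⁻¹ min⁻¹, Ea = 60.0 kJ mol⁻¹)
    E + Z → E + J (k = 75.0 M⁻¹ min⁻¹, Ea = 40.0 kJ mol⁻¹)
    L ⇌ D (K = 0.480, k = 0.550 min⁻¹, Ea = 90.0 kJ mol⁻¹, ΔH = 18.0 kJ mol⁻¹)
    G ⇌ L, rate k5*(cs5 - [L]) while solid is left; crystals form when [L] > cs5 (solubility = 0.720 M, k = 20.0 min⁻¹)
    2 E → X (k = 98.0 M⁻¹ min⁻¹, Ea = 38.0 kJ mol⁻¹)
    (constants at 25 °C)

Q ⇌ Z draws on Q beside the main step, and N as reckoned here leaves it out; of the other steps, two touch the reach. D is made from L, so the output of the main step stands as L plus D. Two E going to X make the reciprocal of [E] climb in a straight line, which multiplies N by ln(g) / (g − 1), g being E charged over E left. Green, with 16.7% of its E left at the end, then has N = 0.834, or 56.6%, and holds 56.7% as L plus D. With Q ⇌ Z left out and the doubling guessed, that nearness is no check: green has 16.9% of its Q left, less than the 43.4% of e^(−N). The neighbour of green charged with 4.2 × 10⁻⁴ M of E, its N scaled by that charge too, keeps 44.7% of its E, so N = 0.375, or 31.3%, and it holds 31.1% as L plus D, of which L is 21.2%.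

All runs stem from a simulated flask for substances that don't exist, noise included.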